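Cuts: once the sulfonyl helper on the ansa-pyrrole nitrogen is removed, ring B (3-methoxy-2H-pyrrole: N1, spiro C2, C3-OMe, C4-H, C5-pyrrolyl) is cut at N1–C2 and C4–C5. This gives 1H-pyrrole-2-carbonitrile and a 2-(1-methoxyvinyl)oxan-2-yl cation, and cutting C2–C3 then leads to a δ-lactone and 1-methoxyvinyllithium.
Enabling feature: the spiro carbon is the anomeric N,O-ketal carbon of the oxane, so it is a latent oxocarbenium ion. The ring C=N that carries pyrrole ring A is a latent nitrile, and C(OMe)=CH is a latent enol ether, so the five ring-B atoms map onto cation + N≡C + C=C.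
Further cuts: the ansa-pyrrole goes back (Paal–Knorr) to a 13-membered 1,4-diketone, and that ring is cut at a CH2–CH2 bond (RCM/hydrogenation). The side chains come off the lactone at C4 (cuprate addition) and C3 (enolate acylation, then Grignard).
Forward ring order: oxanone (RCM), then the 13-membered carbocycle (RCM), then the ansa-pyrrole (12-membered pyrrolophane), then ring B, which closes last. Pyrrole ring A is bought with the nitrile.
Stereochemistry: C–CH3 comes from (S)-pent-4-en-2-ol, and C4 from conjugate addition anti to the methyl group. C3 is set trans to C4 by anti acylation and equilibration, and the spiro centre by axial (anomeric) C–N bond formation on the oxane chair.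

Key step: step 11

Assumption: in the 3,4-fused lactones the 3,4-trans (diequatorial) epimer is taken to be the more stable one, so the enolisable C3 centre settles in the required S configuration.

Step 1
Reactants: 1 (S)-pent-4-en-2-ol; 2 acryloyl chloride
Product: 3 (S)-pent-4-en-2-yl acrylate
Conditions: Et3N, DMAP (cat.), CH2Cl2, 0 °C → rt
Reagents that add atoms: none
Why: O-acylation of a secondary alcohol with an acid chloride, which does not touch the stereocentre.

Step 2
Reactants: 3 (S)-pent-4-en-2-yl acrylate
Product: 4 (S)-6-methyl-5,6-dihydro-2H-pyran-2-one ((S)-parasorbic acid)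
Conditions: Grubbs II (3 mol %), CH2Cl2 (0.01 M), reflux
Reagents that add atoms: none
Why: Ring-closing metathesis of an acrylate with a terminal alkene is a standard entry to 5,6-dihydropyran-2-ones and leaves C6 (S) untouched.

Step 3
Reactants: 4 (S)-parasorbic acid; 5 pent-4-en-1-ylmagnesium bromide
Product: 6 (4S,6S)-6-methyl-4-(pent-4-en-1-yl)oxan-2-one
Conditions: CuBr·SMe2 (10 mol %), THF, −78 → −40 °C; 1 M HCl
Reagents that add atoms: none
Why: Copper-catalysed 1,4-addition of a Grignard reagent, in which axial attack on the half-chair with a pseudo-equatorial C6 methyl delivers the chain anti to the methyl group and sets C4 as S (4,6-trans).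

Step 4
Reactants: 7 succinyl chloride
Product: 8 N1,N4-dimethoxy-N1,N4-dimethylbutanediamide
Conditions: MeNHOMe·HCl (2.2 equiv), pyridine, CH2Cl2, 0 °C → rt
Reagents that add atoms: N,O-dimethylhydroxylamine hydrochloride, CNOC.Cl
Why: Twofold Weinreb amide formation by acylation of the amine with a diacid chloride.

Step 5
Reactants: 6 (4S,6S)-6-methyl-4-(pent-4-en-1-yl)oxan-2-one; 8 bis-Weinreb amide
Product: 9 N-methoxy-N-methyl-4-[(3S,4S,6S)-6-methyl-2-oxo-4-(pent-4-en-1-yl)oxan-3-yl]-4-oxobutanamide
Conditions: LDA (1.1 equiv), THF, −78 °C; 8 (2 equiv), −78 → −20 °C; 1 M HCl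
Reagents that add atoms: none
Why: Crossed Claisen-type C-acylation of a lactone lithium enolate by a Weinreb amide, whose chelated tetrahedral adduct stops further reaction; the acyl group enters anti to the C4 chain and the acidic C3–H lets the product settle as the 3,4-trans (3S) isomer.

Step 6
Reactants: 9 β-keto lactone Weinreb amide; 10 but-3-en-1-ylmagnesium bromide
Product: 11 1-[(3S,4S,6S)-6-methyl-2-oxo-4-(pent-4-en-1-yl)oxan-3-yl]oct-7-ene-1,4-dione
Conditions: 10 (2.5 equiv), THF, −78 → 0 °C; 1 M HCl
Reagents that add atoms: none
Why: Weinreb ketone synthesis, in which the first equivalent of Grignard reagent turns the β-keto lactone into its magnesium enolate and so shields lactone and ketone while the second equivalent adds to the amide.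

Step 7
Reactants: 11 diene-dione
Product: 13 macrocyclic 1,4-diketone lactone (3S,4S,6S), via macrocyclic alkene 12 (not isolated)
Conditions: Grubbs II (10 mol %), CH2Cl2 (1 mM), reflux; then H2 (1 atm), Pd/C, EtOAc, rt
Reagents that add atoms: none
Why: Macrocyclic ring-closing metathesis at high dilution followed by hydrogenation of the crude E/Z alkene is a well-precedented way to 12- to 14-membered carbocycles, is helped here by the gauche trans-diequatorial side chains, and touches no stereocentre.

Step 8
Reactants: 13 macrocyclic 1,4-diketone lactone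
Product: 14 pyrrolophane lactone (3S,4S,6S)
Conditions: NH4OAc (20 equiv), AcOH–toluene 1:4, 90 °C
Reagents that add atoms: ammonium acetate, CC(=O)[O-].[NH4+]
Why: Paal–Knorr pyrrole synthesis on a macrocyclic 1,4-diketone; C3 is re-formed by protonation of the exocyclic enamine tautomer and, being enolisable, should equilibrate to the trans-diequatorial 3S epimer.

Step 9
Reactants: 14 pyrrolophane lactone; 15 methyl vinyl ether
Product: 18 triethylsilyl ketal of the 2-(1-methoxyvinyl) hemiketal, via 1-methoxyvinyllithium 16 (not isolated), via dilithio hemiketalate 17 (not isolated)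
Conditions: 15, t-BuLi, THF, −78 → 0 °C; 14, −78 °C; TESOTf, −78 → −40 °C; aq NaHCO3
Reagents that add atoms: triethylsilyl trifluoromethanesulfonate, CC[Si](CC)(CC)OS(=O)(=O)C(F)(F)F
Why: 1,2-Addition of an α-alkoxyvinyllithium to a δ-lactone stops at the tetrahedral lithium hemiketalate at −78 °C, which the silyl triflate traps on oxygen, while prior N-lithiation of the pyrrole lowers the acidity of C3–H and so protects that centre (the new C2 centre need not be controlled because step 11 erases it).

Step 10
Reactants: 18 triethylsilyl ketal
Product: 19 N-SES triethylsilyl ketal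
Conditions: KHMDS (1.1 equiv), THF, −78 → 0 °C; SESCl, 0 °C → rt
Reagents that add atoms: 2-(trimethylsilyl)ethanesulfonyl chloride, C[Si](C)(C)CCS(=O)(=O)Cl
Why: N-sulfonylation of a potassium pyrrolide, clean here because the closed ketal has no acidic C–H; the sulfonyl group is the helper that switches off the nucleophilic β-carbons of the ansa-pyrrole for step 11.

Step 11
Reactants: 19 N-SES triethylsilyl ketal; 20 1H-pyrrole-2-carbonitrile
Product: 23 N-SES-premarineosin A, via oxocarbenium ion 21 (not isolated), via nitrilium ion 22 (not isolated)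
Conditions: 20 (10 equiv), TMSOTf (1.2 equiv), 2,6-di-tert-butyl-4-methylpyridine (1.5 equiv), 4 Å MS, CH2Cl2 (5 mM), −78 → −20 °C; aq NaHCO3
Reagents that add atoms: none
Why: Proposed new method: TMSOTf ionises the silyl ketal to the 2-(1-methoxyvinyl)oxocarbenium ion 21, the nitrile nitrogen of 20 adds in Ritter fashion to give nitrilium ion 22, the released enol ether attacks the nitrilium carbon through its CH2 terminus, and proton loss from the resulting methoxycarbenium ion gives the conjugated 3-methoxy-2H-pyrrole, so one C–N bond, one C–C bond, ring A and the spiro centre arrive in one operation. The closest known reaction type is the TMSOTf-mediated formal [3+2] cycloaddition of nitriles (2-cyanopyrroles included) with donor–acceptor cyclopropanes, which runs through the same oxocarbenium, nitrilium and five-ring imine sequence, together with the Ritter and Houben–Hoesch reactions; new here are the 1-alkoxy-2-methoxyallyl cation as the three-carbon partner and the ketal-type spiro carbon. The only ring closed is the 2H-pyrrole, by a 5-endo-dig attack of the enol ether carbon on the nitrilium carbon. The spiro centre is controlled by the oxane chair: the slim linear nitrile bonds along the axial trajectory (kinetic anomeric effect, as in the nitrile effect of glycosylation) on the face that also holds the axial C6 methyl, the bulkier methoxyvinyl group stays equatorial, and this N-axial (R) arrangement is also the anomerically favoured one, so reversible nitrile addition should not erode it. Regioselectivity (N to C2, not to the CH2 terminus of the allyl cation) rests on the ring oxygen, which localises the charge at C2, and on the reversibility of nitrile addition, since only the C2 adduct has an enol ether placed to close. Chemoselectivity rests on the SES group, without which C4 of the ansa-pyrrole would close a six-membered ring on the nitrilium carbon in Bischler–Napieralski fashion, and further on the blocked α-positions of that pyrrole, the low nucleophilicity of the cyano-substituted pyrrole, and high dilution with excess nitrile and a hindered base.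

Step 12
Reactants: 23 N-SES-premarineosin A
Product: 24 premarineosin A
Conditions: TBAF (3 equiv), THF, 50 °C; H2O
Reagents that add atoms: none
Why: Fluoride-induced β-elimination of the SES group (attack at the remote silicon, loss of ethene and SO2) frees the pyrrole N–H under non-acidic conditions that should leave the N,O-ketal, the enol ether and all four stereocentres untouched.

Compound list
1 | (S)-pent-4-en-2-ol | C[C@H](O)CC=C | starting material
2 | acryloyl chloride | C=CC(=O)Cl | starting material
3 | (S)-pent-4-en-2-yl acrylate | C=CC(=O)O[C@@H](C)CC=C | intermediate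
4 | (S)-6-methyl-5,6-dihydro-2H-pyran-2-one ((S)-parasorbic acid) | C[C@H]1CC=CC(=O)O1 | intermediate
5 | pent-4-en-1-ylmagnesium bromide (commercial THF solution) | C=CCCC[Mg]Br | starting material
6 | (4S,6S)-6-methyl-4-(pent-4-en-1-yl)oxan-2-one (4,6-trans) | O=C1O[C@@H](C)C[C@H](CCCC=C)C1 | intermediate
7 | succinyl chloride | O=C(Cl)CCC(=O)Cl | starting material
8 | N1,N4-dimethoxy-N1,N4-dimethylbutanediamide | CON(C)C(=O)CCC(=O)N(C)OC | intermediate
9 | N-methoxy-N-methyl-4-[(3S,4S,6S)-6-methyl-2-oxo-4-(pent-4-en-1-yl)oxan-3-yl]-4-oxobutanamide | O=C1O[C@@H](C)C[C@H](CCCC=C)[C@H]1C(=O)CCC(=O)N(C)OC | intermediate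
10 | but-3-en-1-ylmagnesium bromide (commercial THF solution) | C=CCC[Mg]Br | starting material
11 | 1-[(3S,4S,6S)-6-methyl-2-oxo-4-(pent-4-en-1-yl)oxan-3-yl]oct-7-ene-1,4-dione | O=C1O[C@@H](C)C[C@H](CCCC=C)[C@H]1C(=O)CCC(=O)CCC=C | intermediate
12 | macrocyclic alkene: (3S,4S,6S)-6-methyloxan-2-one fused at C3–C4 to a 13-membered ring C3–CO–CH2CH2–CO–CH2CH2–CH=CH–(CH2)3–C4 (E/Z mixture) | O=C1O[C@@H](C)C[C@@H]2CCCC=CCCC(=O)CCC(=O)[C@H]21 | intermediate
13 | macrocyclic 1,4-diketone lactone: as 12 with the alkene saturated, C3–CO–CH2CH2–CO–(CH2)7–C4 | O=C1O[C@@H](C)C[C@@H]2CCCCCCCC(=O)CCC(=O)[C@H]21 | intermediate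
14 | pyrrolophane lactone: (3S,4S,6S)-6-methyloxan-2-one with C3 bonded to C2 of a 1H-pyrrole and C4 joined to C5 of the same pyrrole by a (CH2)7 chain | O=C1O[C@@H](C)C[C@@H]2CCCCCCCc3ccc([nH]3)[C@H]21 | intermediate
15 | methyl vinyl ether | C=COC | starting material
16 | 1-methoxyvinyllithium | [Li]C(=C)OC | intermediate
17 | dilithio hemiketalate: adduct of 16 to the lactone carbonyl of N-lithiated 14 | C=C(OC)C1(O[Li])O[C@@H](C)C[C@@H]2CCCCCCCc3ccc(n3[Li])[C@H]21 | intermediate
18 | triethylsilyl ketal: (3S,4S,6S)-2-(1-methoxyvinyl)-6-methyl-2-(triethylsilyloxy)oxane carrying the ansa-pyrrole of 14 (either C2 anomer; the centre is erased in step 11) | C=C(OC)C1(O[Si](CC)(CC)CC)O[C@@H](C)C[C@@H]2CCCCCCCc3ccc([nH]3)[C@H]21 | intermediate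
19 | N-SES triethylsilyl ketal: 18 with 2-(trimethylsilyl)ethanesulfonyl on the pyrrole nitrogen | C=C(OC)C1(O[Si](CC)(CC)CC)O[C@@H](C)C[C@@H]2CCCCCCCc3ccc(n3S(=O)(=O)CC[Si](C)(C)C)[C@H]21 | intermediate
20 | 1H-pyrrole-2-carbonitrile | N#Cc1ccc[nH]1 | starting material
21 | oxocarbenium ion (triflate): 2-(1-methoxyvinyl)oxan-1-ium-1-ene derived from 19 | C=C(OC)C1=[O+][C@@H](C)C[C@@H]2CCCCCCCc3ccc(n3S(=O)(=O)CC[Si](C)(C)C)[C@H]21.[O-]S(=O)(=O)C(F)(F)F | intermediate
22 | nitrilium ion (triflate): axial N-(oxan-2-yl) nitrilium of 20, with the methoxyvinyl group equatorial | C=C(OC)[C@]1([N+]#Cc4ccc[nH]4)O[C@@H](C)C[C@@H]2CCCCCCCc3ccc(n3S(=O)(=O)CC[Si](C)(C)C)[C@H]21.[O-]S(=O)(=O)C(F)(F)F | intermediate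
23 | N-SES-premarineosin A: the target with 2-(trimethylsilyl)ethanesulfonyl on the ansa-pyrrole nitrogen | COC1=CC(c2ccc[nH]2)=N[C@]12O[C@@H](C)C[C@@H]1CCCCCCCc3ccc(n3S(=O)(=O)CC[Si](C)(C)C)[C@H]12 | intermediate
24 | premarineosin A (spiro C R; C–CH3 S; chain-bearing CH S; pyrrolyl-bearing CH S) | COC1=CC(c2ccc[nH]2)=N[C@]12O[C@@H](C)C[C@@H]1CCCCCCCc3ccc([nH]3)[C@H]12 | target

Total step count: 12. Longest linear sequence: 11 steps (steps 1–3 and 5–12).

Steps most likely to fail

Step 11. Four things may go wrong:
- The nitrile may bond at the CH2 terminus of the allyl cation.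
- The cation may lose the C3 proton.
- The bent 5-endo-dig closure may be slower than hydrolysis of the nitrilium ion on work-up.
- Facial selectivity at the spiro carbon may be poor.

The fallback sets out from 14 and comes back at 24, using known reactions only and needing no sulfonyl helper. Methyl (E)-3-methoxyacrylate is lithiated at its β-carbon (LDA, THF, −90 °C) and added to 14. The hemiketal alkoxide then closes onto the ester to give the spiro methyl tetronate F1. Aluminium amide aminolysis (AlMe3/NH4Cl) opens the butenolide to the primary amide, and camphorsulfonic acid closes nitrogen onto the ketal carbon under anomeric control to give the spiro 4-methoxy-3-pyrrolin-2-one F2. Activation of this lactam with Tf2O, followed by a large excess of pyrrole (Vilsmeier–Haack-type condensation), installs ring A and gives 24.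

Step 9. Deprotonation at C3 may compete with carbonyl addition. The hemiketalate may also open before silylation, so that silicon ends on the secondary oxygen.

The fallback sets out from 14 and comes back at 18. The lactone is opened with Me2AlN(OMe)Me to the hydroxy Weinreb amide F3, whose α-CH is far less acidic than that of the lactone. Excess 16 then adds once through the chelated adduct, after O- and N-deprotonation. Neutral work-up lets the δ-hydroxy ketone close to the free hemiketal F4, and TESOTf/2,6-lutidine at −78 °C silylates the closed form to give 18.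

Step 8. Closure of the strained pyrrolophane may be slow, ammonia may open the lactone, and re-protonation at C3 may be poorly controlled.

The fallback sets out from 6 and comes back at 14, and it sets C3 kinetically:
- Pyrrole-2-carbaldehyde and allylmagnesium bromide give 1-(1H-pyrrol-2-yl)but-3-en-1-ol F5.
- NaBH4 in refluxing 2-propanol reduces F5, through the azafulvene, to 2-(but-3-en-1-yl)-1H-pyrrole F6.
- Compound 6 and excess F6 are deprotonated together with LiHMDS and oxidised with copper(II) 2-ethylhexanoate (oxidative enolate–pyrrole heterocoupling). The pyrrole enters anti to the C4 chain and gives the 3,4-trans diene lactone F7.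
- Ring-closing metathesis at high dilution gives the unsaturated pyrrolophane lactone F8.
- Hydrogenation over Pd/C gives 14.

Further compounds
F1 | step 11 | spiro methyl tetronate: 4-methoxyfuran-2(5H)-one spiro-fused at C5 to C2 of the oxane of 14 (acyloxy oxygen axial) | COC1=CC(=O)O[C@]12O[C@@H](C)C[C@@H]1CCCCCCCc3ccc([nH]3)[C@H]12
F2 | step 11 | spiro lactam: 4-methoxy-1,5-dihydro-2H-pyrrol-2-one spiro-fused at C5 to C2 of the oxane of 14 (nitrogen axial) | COC1=CC(=O)N[C@]12O[C@@H](C)C[C@@H]1CCCCCCCc3ccc([nH]3)[C@H]12
F3 | step 9 | hydroxy Weinreb amide from ring opening of 14 | C[C@H](O)C[C@@H]1CCCCCCCc2ccc([nH]2)[C@H]1C(=O)N(C)OC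
F4 | step 9 | free 2-(1-methoxyvinyl) hemiketal (anomers in equilibrium) | C=C(OC)C1(O)O[C@@H](C)C[C@@H]2CCCCCCCc3ccc([nH]3)[C@H]21
F5 | step 8 | 1-(1H-pyrrol-2-yl)but-3-en-1-ol (racemic) | C=CCC(O)c1ccc[nH]1
F6 | step 8 | 2-(but-3-en-1-yl)-1H-pyrrole | C=CCCc1ccc[nH]1
F7 | step 8 | (3S,4S,6S)-3-[5-(but-3-en-1-yl)-1H-pyrrol-2-yl]-6-methyl-4-(pent-4-en-1-yl)oxan-2-one | O=C1O[C@@H](C)C[C@H](CCCC=C)[C@H]1c2ccc(CCC=C)[nH]2
F8 | step 8 | unsaturated pyrrolophane lactone (E/Z), 14 with a CH=CH in the ansa chain | O=C1O[C@@H](C)C[C@@H]2CCCC=CCCc3ccc([nH]3)[C@H]21
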